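The numbers in the tables are simulated on assumed constants; noise was put on by code.

- The easy step first: the zeta run is this very flask followed so far, and its highest reading is 33% at 2.50 h.

- zeta: free monomer 0.18 M; transfer agent 5.4 mM; capture agent 9 mM; initiator 1.8 mM; the very flask that is asked about, followed so far
- flask: free monomer 0.18 M; transfer agent 5.40 mM; capture agent 9.00 mM; initiator 1.8 mM; time 20 h

zeta run (percent of the free monomer charged)

| time / h | monomer in chains / % |
|---|---|
| 0.667 | 12 |
| 1.00 | 16 |
| 1.50 | 28 |
| 2.50 | 33 |
| 4.00 | 29 |
| 5.00 | 29 |
| 8.00 | 23 |

(scatter of a reading: 1.5 percentage points)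

- when, up to 20 h, the flask holds most monomer in chains
- the amount of monomer in chains, in percent of the free monomer charged, at that time



- From above, I set the top of my bracket at that reading plus two standard deviations, an estimate that comes to 36.0%.
- To bound it from below, I take the fall lifetime of [monomer in chains], the time in which the late readings would drop by a factor e. From 29% at 4.00 h to 23% at 8.00 h, it comes to 17.3 h.
- Counting back along that lifetime from 4.00 h to 2.50 h gives 31.6%, a reading-based floor that carries their scatter.
- The readings at 1.50 h and 4.00 h both lie below the one at 2.50 h, so I place the peak between those times, and I commit to the middle of the height bracket, 33.8%.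
- The forecast says 3 h (2.2 h to 4 h) and 31.5% (29.5% to 34%), just under my floor, and adds: “The peak is flat, so its time is less certain than its height.”
- This flask peaks at 2.65 h with 33.8%, inside my bracket.

    free monomer + initiator → living end + monomer in chains (k = 0.00170 M⁻¹ s⁻¹)
    free monomer + living end → monomer in chains + living end, rate k2*[living end]*[free monomer] (k = 0.130 M⁻¹ s⁻¹)
    living end + transfer agent → dead chain (kL = 0.00600 M⁻¹ s⁻¹)
    monomer in chains ⇌ isomer of the product (K = 2.60, k = 1.50 × 10⁻⁴ s⁻¹)
    living end + capture agent → trapped intermediate (k = 0.0110 M⁻¹ s⁻¹)
    monomer in chains → over-reaction product (k = 1.80 × 10⁻⁸ s⁻¹)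

- In this flask, the conversion of free monomer into monomer in chains has half its turnover up to the longest time allowed behind it at 1.69 h, and the conversion of monomer in chains into isomer of the product at 3.05 h. That second step has 97% of its turnover done by 10.0 h, and from the peak to 20 h this flask falls 0.355 fall lifetimes to 23.7%, while 1.00 lifetimes of time pass. The neighbour charged with 0.036 M of capture agent goes from its best of 20.3% to 12.1% at 20 h, which is 0.517 fall lifetimes.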